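**Plan**

1. Atoms carry the locants of the target: ring A = C1(CH3)=C2–C3(OH)–C4(Br)–C5(CH3)2, spiro carbon C6, ring B = C7H2–C8(Br)=C9(CH3)–C10H2–C11H2.
2. Retrosynthesis: C3–OH and C4–Br go back to the ring A enone. In ring B the vinylic carbon C8 is cut out with its bromine at both ring bonds (C7–C8, C8–C9) as dibromocarbene, leaving a spiro 3-methylcyclopentene C6–C7=C9–C10–C11. That ring is cut at C7=C9 (metathesis) and at the two exocyclic bonds of C6 (allylation, alkylation), back to 3-ethoxy-5,5-dimethylcyclohex-2-en-1-one.
3. Forward: ring A is present from the start; C6 is made quaternary; the five-membered ring is closed by metathesis; enone transposition; one-carbon expansion of the five-membered ring to ring B; allylic debromination; C4 bromination; C3 reduction.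
4. Enabling feature: C8 is an sp2 carbon bearing bromine, flanked by C7 (the CH2 next to the spiro carbon) and the methyl-bearing C9. This is the pattern produced by cyclopropyl-to-allyl opening of the dibromocarbene adduct of a C7=C9 cyclopentene, so the vinylic bromide, which zerovalent palladium and metathesis catalysts would not tolerate, enters late and in the ring-forming event.
5. Stereochemistry: C6 from an enantioselective decarboxylative allylation, untouched afterwards (both faces of carbene attack converge); C4 from substrate-controlled enolate bromination; C3 from axial hydride delivery cis to bromine.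

Key step: step 7

Remark: the sense of induction in step 3 is assumed from the 2-alkyl-2-allylcyclohexanone series, where the (S)-PHOX ligand delivers the allyl group to the enolate face that corresponds here to (R)-6.

**Step 1**
Reactants: 1 3-ethoxy-5,5-dimethylcyclohex-2-en-1-one; 2 4-bromo-2-methylbut-1-ene
Product: 3 rac-3-ethoxy-5,5-dimethyl-6-(3-methylbut-3-en-1-yl)cyclohex-2-en-1-one
Conditions: LiN(i-Pr)2, THF, −78 °C; then 2, DMPU, −78 to 23 °C
Reagents that add atoms: 4-bromo-2-methylbut-1-ene (2), C=C(C)CCBr
Why: Kinetic α′-deprotonation of the vinylogous ester (Stork–Danheiser mode) and SN2 alkylation by the primary bromide should give 3; the new stereocentre is racemic and is erased in step 2.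

**Step 2**
Reactants: 3 rac-3-ethoxy-5,5-dimethyl-6-(3-methylbut-3-en-1-yl)cyclohex-2-en-1-one; 4 allyl chloroformate
Product: 5 5-ethoxy-3,3-dimethyl-2-(3-methylbut-3-en-1-yl)cyclohexa-1,5-dien-1-yl prop-2-en-1-yl carbonate
Conditions: LiN(i-Pr)2, TMEDA, THF, −78 °C; then 4, −78 to 0 °C
Reagents that add atoms: allyl chloroformate (4), C=CCOC(Cl)=O
Why: The hindered, fully substituted lithium enolate should be acylated on oxygen (enol carbonate formation), which fixes the enolate regiochemistry for step 3 and removes the stereocentre.

**Step 3**
Reactants: 5 5-ethoxy-3,3-dimethyl-2-(3-methylbut-3-en-1-yl)cyclohexa-1,5-dien-1-yl prop-2-en-1-yl carbonate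
Product: 6 (R)-3-ethoxy-5,5-dimethyl-6-(3-methylbut-3-en-1-yl)-6-(prop-2-en-1-yl)cyclohex-2-en-1-one
Conditions: Pd2(dba)3 (2.5 mol %), (S)-(CF3)3-t-BuPHOX (6 mol %), toluene, 30 °C
Reagents that add atoms: none
Why: Enantioselective decarboxylative allylic alkylation (decarboxylative Tsuji–Trost reaction): zerovalent palladium ionises the allyl carbonate, CO2 is lost, and the palladium-bound enolate and allyl fragment recombine inside the pocket of the electron-poor PHOX ligand, which selects the enolate face and sets the quaternary carbon (the later spiro centre C6) as R.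

**Step 4**
Reactants: 6 (R)-3-ethoxy-5,5-dimethyl-6-(3-methylbut-3-en-1-yl)-6-(prop-2-en-1-yl)cyclohex-2-en-1-one
Product: 7 (R)-3-ethoxy-5,5-dimethyl-6-(3-methylbut-3-en-1-yl)-6-[(E)-prop-1-en-1-yl]cyclohex-2-en-1-one
Conditions: RuHCl(CO)(PPh3)3 (5 mol %), toluene, 80 °C
Reagents that add atoms: none
Why: Ruthenium hydride insertion and β-hydride elimination (olefin isomerisation) should move the terminal double bond by one position, stopping at the quaternary carbon; the monosubstituted alkene should react much faster than the 1,1-disubstituted one, and no stereocentre is touched.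

**Step 5**
Reactants: 7 (R)-3-ethoxy-5,5-dimethyl-6-(3-methylbut-3-en-1-yl)-6-[(E)-prop-1-en-1-yl]cyclohex-2-en-1-one
Product: 8 (R)-8-ethoxy-2,10,10-trimethylspiro[4.5]deca-1,7-dien-6-one
Conditions: second-generation Grubbs catalyst (5 mol %), CH2Cl2, 40 °C
Reagents that add atoms: none
Why: Ring-closing olefin metathesis between the propenyl group and the isopropenyl terminus should close the five-membered ring C6–C7=C9–C10–C11 with loss of propene; the quaternary stereocentre becomes the spiro centre unchanged.

**Step 6**
Reactants: 8 (R)-8-ethoxy-2,10,10-trimethylspiro[4.5]deca-1,7-dien-6-one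
Product: 10 (R)-2,6,10,10-tetramethylspiro[4.5]deca-1,6-dien-8-one, via tertiary carbinol 9 (not isolated)
Conditions: MeLi, CeCl3, THF, −78 to 0 °C; then 1 M HCl, 23 °C
Reagents that add atoms: methyllithium, [Li]C
Why: Stork–Danheiser enone transposition: CeCl3-assisted 1,2-addition of MeLi to the hindered ketone, then acid hydrolysis of the enol ether with loss of the tertiary hydroxyl should give the 3-methyl enone of ring A; the carbinol stereocentre of 9 is transient.

**Step 7**
Reactants: 10 (R)-2,6,10,10-tetramethylspiro[4.5]deca-1,6-dien-8-one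
Product: 12 (6R)-7,8-dibromo-1,5,5,9-tetramethylspiro[5.5]undeca-1,8-dien-3-one (both C7 epimers, in equilibrium with the tertiary allylic isomer; taken on crude), via dibromocyclopropane 11 (not isolated)
Conditions: PhHgCBr3 (2 equiv), benzene, 80 °C
Reagents that add atoms: phenyl(tribromomethyl)mercury, BrC(Br)(Br)[Hg]c1ccccc1
Why: PhHgCBr3 releases dibromocarbene at 80 °C under neutral conditions, and the carbene adds in a concerted, cheletropic [2+1] fashion to the C7=C9 double bond of the cyclopentene, the only electron-rich alkene of 10. In the adduct 11 the bromine lying over the five-membered ring ionises in concert with disrotatory 2π-electrocyclic opening of the cyclopropane (cyclopropyl-to-allyl cation rearrangement), the C7–C9 bond breaks, and bromide returns to the 2-bromoallyl cation to give 12, so the ring C6–C7–C9–C10–C11 has gained the carbene carbon as C8 between C7 and C9. The closest known reaction type is the classical one-carbon ring expansion of cyclopentenes to 2,3-dibromocyclohexenes through their dibromocarbene adducts, including that of 1-methylcyclopentene. The only ring that is closed is the three-membered one (suprafacial [2+1] closure), and it is opened again in the same flask; the six-membered ring is formed by expansion, driven by release of about 27 kcal/mol of cyclopropane strain and by the tertiary, bromine-stabilised allyl cation. The new stereocentres (the two cyclopropane carbons of 11, then C7 of 12) are not controlled and need not be, because both faces of carbene attack and all epimers and allylic isomers of 12 give the same allyl cation in step 8, whereas the spiro carbon C6 is not a reacting atom and keeps its configuration. The selectivities needed are attack on the cyclopentene and not on the ring A alkene, secured by conjugation of the latter with the ketone and its β,β-disubstitution, and entry of the new carbon between C7 and C9, secured by the position of the cyclopentene double bond next to the spiro carbon.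

**Step 8**
Reactants: 12 (6R)-7,8-dibromo-1,5,5,9-tetramethylspiro[5.5]undeca-1,8-dien-3-one
Product: 13 (R)-8-bromo-1,5,5,9-tetramethylspiro[5.5]undeca-1,8-dien-3-one
Conditions: Et3SiH, AgOSO2CF3 (AgOTf), 2,6-di-tert-butyl-4-methylpyridine, CH2Cl2, −40 to 0 °C
Reagents that add atoms: none
Why: Silver-assisted ionisation of the allylic C–Br bond should give the 2-bromoallyl cation common to all isomers of 12, and hydride transfer from the silane (ionic hydrogenation) to its secondary terminus C7 should give the tetrasubstituted bromoalkene; this is the same net change as the classical hydride reduction of 2,3-dibromocyclohexenes to 1-bromocyclohexenes, run in the SN1 manifold so that the enone, the vinylic bromide and the spiro centre are untouched.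

**Step 9**
Reactants: 13 (R)-8-bromo-1,5,5,9-tetramethylspiro[5.5]undeca-1,8-dien-3-one
Product: 15 (4S,6S)-4,8-dibromo-1,5,5,9-tetramethylspiro[5.5]undeca-1,8-dien-3-one, via silyl dienol ether 14 (not isolated)
Conditions: LiN(i-Pr)2, THF, −78 °C; Me3SiCl; then NBS, THF, −78 °C
Reagents that add atoms: N-bromosuccinimide, O=C1CCC(=O)N1Br; chlorotrimethylsilane, C[Si](C)(C)Cl (silicon is carried by 14 only)
Why: Kinetic α′-deprotonation should give the cross-conjugated silyl dienol ether, which NBS brominates at C4 (α-halogenation of a silyl enol ether); bromine is expected to enter on the face of the flatter allylic C7 arm, trans to the saturated C11–C10 arm at the spiro carbon, giving the (4S) epimer with equatorial bromine.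

**Step 10**
Reactants: 15 (4S,6S)-4,8-dibromo-1,5,5,9-tetramethylspiro[5.5]undeca-1,8-dien-3-one
Product: 16 (3S,4S,6S)-4,8-dibromo-1,5,5,9-tetramethylspiro[5.5]undeca-1,8-dien-3-ol (target)
Conditions: NaBH4, CeCl3·7H2O, MeOH, −78 °C
Reagents that add atoms: none
Why: Luche 1,2-reduction: axial delivery of hydride by the small cerium-activated borohydride to the half-chair enone with equatorial bromine should give the equatorial (3S) alcohol trans to bromine, which is also the more stable diequatorial bromohydrin.

**Compound list**

1 | 3-ethoxy-5,5-dimethylcyclohex-2-en-1-one | CCOC1=CC(=O)CC(C)(C)C1 | starting material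
2 | 4-bromo-2-methylbut-1-ene | C=C(C)CCBr | starting material
3 | rac-3-ethoxy-5,5-dimethyl-6-(3-methylbut-3-en-1-yl)cyclohex-2-en-1-one | CCOC1=CC(=O)C(CCC(C)=C)C(C)(C)C1 | intermediate
4 | allyl chloroformate | C=CCOC(Cl)=O | starting material
5 | 5-ethoxy-3,3-dimethyl-2-(3-methylbut-3-en-1-yl)cyclohexa-1,5-dien-1-yl prop-2-en-1-yl carbonate | C=CCOC(=O)OC1=C(CCC(C)=C)C(C)(C)CC(OCC)=C1 | intermediate
6 | (R)-3-ethoxy-5,5-dimethyl-6-(3-methylbut-3-en-1-yl)-6-(prop-2-en-1-yl)cyclohex-2-en-1-one | O=C1C=C(OCC)CC(C)(C)[C@]1(CC=C)CCC(C)=C | intermediate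
7 | (R)-3-ethoxy-5,5-dimethyl-6-(3-methylbut-3-en-1-yl)-6-[(E)-prop-1-en-1-yl]cyclohex-2-en-1-one | O=C1C=C(OCC)CC(C)(C)[C@]1(/C=C/C)CCC(C)=C | intermediate
8 | (R)-8-ethoxy-2,10,10-trimethylspiro[4.5]deca-1,7-dien-6-one | O=C1C=C(OCC)CC(C)(C)[C@]12CCC(C)=C2 | intermediate
9 | (5R)-8-ethoxy-2,6,10,10-tetramethylspiro[4.5]deca-1,7-dien-6-ol (both carbinol epimers) | CC1(O)C=C(OCC)CC(C)(C)[C@]12CCC(C)=C2 | intermediate
10 | (R)-2,6,10,10-tetramethylspiro[4.5]deca-1,6-dien-8-one | CC1=CC(=O)CC(C)(C)[C@]12CCC(C)=C2 | intermediate
11 | 6,6-dibromo-5-methylbicyclo[3.1.0]hexane spiro-fused at its C2 to C4 of the 3,5,5-trimethylcyclohex-2-en-1-one ring (diastereomer with the CBr2 carbon anti to the gem-dimethyl carbon drawn; the other converges) | CC1=CC(=O)CC(C)(C)[C@]12CC[C@]3(C)C(Br)(Br)[C@H]23 | intermediate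
12 | (6R)-7,8-dibromo-1,5,5,9-tetramethylspiro[5.5]undeca-1,8-dien-3-one (C7 epimers) | CC1=CC(=O)CC(C)(C)[C@]12CCC(C)=C(Br)C2Br | intermediate
13 | (R)-8-bromo-1,5,5,9-tetramethylspiro[5.5]undeca-1,8-dien-3-one | CC1=CC(=O)CC(C)(C)[C@]12CCC(C)=C(Br)C2 | intermediate
14 | (S)-[(8-bromo-1,5,5,9-tetramethylspiro[5.5]undeca-1,3,8-trien-3-yl)oxy]trimethylsilane | CC1=CC(O[Si](C)(C)C)=CC(C)(C)[C@]12CCC(C)=C(Br)C2 | intermediate
15 | (4S,6S)-4,8-dibromo-1,5,5,9-tetramethylspiro[5.5]undeca-1,8-dien-3-one | CC1=CC(=O)[C@@H](Br)C(C)(C)[C@]12CCC(C)=C(Br)C2 | intermediate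
16 | (3S,4S,6S)-4,8-dibromo-1,5,5,9-tetramethylspiro[5.5]undeca-1,8-dien-3-ol | CC1=C[C@H](O)[C@@H](Br)C(C)(C)[C@]12CCC(C)=C(Br)C2 | target

Total step count: 10. Longest linear sequence: 10 steps (from 1).

**Steps most likely to fail**

Step 8. The hydride may be delivered to the tertiary terminus C9 of the ambident bromoallyl cation instead of the neopentyl-type secondary terminus C7, or the silane may reduce silver ion before the halide is abstracted. The fallback replaces the cationic by a radical manifold. It sets out from 12 and comes back at 13: Bu3SnH (1.05 equiv) and AIBN in benzene at 80 °C should cleave only the allylic C–Br bond, and the allyl radical should take hydrogen at its less substituted terminus C7 to give the tetrasubstituted alkene; the vinylic bromide reacts far more slowly. No new compound is formed.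

Step 9. The two arms at the spiro carbon (C7H2 and C11H2) are both methylene groups, so facial discrimination in the bromination of 14 may be poor; γ-deprotonation at the C1 methyl could also compete. The fallback moves the bromination ahead of the ring expansion, where the two arms are a vinylic CH and a CH2 and differ much more. It sets out from 10 and comes back at 15. LiN(i-Pr)2 and Me3SiCl should give the silyl dienol ether (5S)-trimethyl[(2,6,10,10-tetramethylspiro[4.5]deca-1,6,8-trien-8-yl)oxy]silane F1, which NBS should brominate trans to the CH2 arm to give (5S,9S)-9-bromo-2,6,10,10-tetramethylspiro[4.5]deca-1,6-dien-8-one F2. This α-bromoketone has no β-hydrogen and does not ionise with silver ion, so the conditions of step 7 should convert it through the dibromocyclopropane adduct of the bromoketone F3 into (4S)-4,7,8-tribromo-1,5,5,9-tetramethylspiro[5.5]undeca-1,8-dien-3-one F4, and the conditions of step 8 should then give 15. An unwanted C4 epimer can in either order be separated and returned to the debromo ketone with Zn in AcOH.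

Step 10. Equatorial attack of hydride, favoured by the syn-axial methyl group on C5, would give the cis (3R) alcohol instead of the trans one; loss of bromide is a lesser concern. The fallback accepts the cis alcohol and inverts it. It sets out from 15 and comes back at 16. A bulky hydride (LiBH(s-Bu)3 or i-Bu2AlH, −78 °C) should give by equatorial attack (3R,4S,6S)-4,8-dibromo-1,5,5,9-tetramethylspiro[5.5]undeca-1,8-dien-3-ol F5. Mitsunobu inversion (4-nitrobenzoic acid, PPh3, diisopropyl azodicarboxylate, THF) should give (3S,4S,6S)-4,8-dibromo-1,5,5,9-tetramethylspiro[5.5]undeca-1,8-dien-3-yl 4-nitrobenzoate F6. Reductive ester cleavage with i-Bu2AlH in CH2Cl2 at −78 °C, which avoids base and hence epoxide closure, should release 16.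

**Further compounds**

F0 | step 8 | none | none
F1 | step 9 | (5S)-trimethyl[(2,6,10,10-tetramethylspiro[4.5]deca-1,6,8-trien-8-yl)oxy]silane | CC1=CC(O[Si](C)(C)C)=CC(C)(C)[C@]12CCC(C)=C2
F2 | step 9 | (5S,9S)-9-bromo-2,6,10,10-tetramethylspiro[4.5]deca-1,6-dien-8-one | CC1=CC(=O)[C@@H](Br)C(C)(C)[C@]12CCC(C)=C2
F3 | step 9 | dibromocyclopropane adduct of the bromoketone (one diastereomer drawn) | CC1=CC(=O)[C@@H](Br)C(C)(C)[C@]12CC[C@]3(C)C(Br)(Br)[C@H]23
F4 | step 9 | (4S)-4,7,8-tribromo-1,5,5,9-tetramethylspiro[5.5]undeca-1,8-dien-3-one (C7 epimers) | CC1=CC(=O)[C@@H](Br)C(C)(C)[C@]12CCC(C)=C(Br)C2Br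
F5 | step 10 | (3R,4S,6S)-4,8-dibromo-1,5,5,9-tetramethylspiro[5.5]undeca-1,8-dien-3-ol | CC1=C[C@@H](O)[C@@H](Br)C(C)(C)[C@]12CCC(C)=C(Br)C2
F6 | step 10 | (3S,4S,6S)-4,8-dibromo-1,5,5,9-tetramethylspiro[5.5]undeca-1,8-dien-3-yl 4-nitrobenzoate | CC1=C[C@H](OC(=O)c3ccc(cc3)[N+](=O)[O-])[C@@H](Br)C(C)(C)[C@]12CCC(C)=C(Br)C2
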